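**Plan**

1. Retrosynthetic cuts, in order: the nine O–benzyl bonds and the C8–Br bond of the lower unit; C3–O and C2–H of the upper ring C; then O1–C2 and C4a–C4 of the upper ring C together, which releases phloroglucinol and a chalcone; then the chalcone C=C bond; last the C6–CHO bond of the lower unit.
2. Forward: (+)-gallocatechin supplies the whole lower unit. It is benzylated, blocked at C8 with bromine, formylated at C6 and condensed with 3,4,5-tris(benzyloxy)acetophenone, so the 4→6 interflavan bond exists before the upper unit does. The upper ring C is then closed onto phloroglucinol (the upper ring A) in one operation, hydroborated, and everything is unmasked by one hydrogenolysis.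
3. Enabling feature: the upper ring A is a phloroglucinol, the enol of a cyclic triketone, so C4a and the oxygen on C8a form a C,O-1,3-dinucleophile. C4 and C2 are both benzylic and 1,3-related, and C4 sits on the electron-rich ring A of the lower unit, so the enone C4=C3–C2=O is the matching 1,3-dielectrophile and ring C is the product of a formal [3+3] annulation.
4. Stereochemistry: C2 and C3 of the lower unit are bought with (+)-gallocatechin. C4 of the upper unit is set by a chiral Brønsted acid in the annulation. C2 and C3 of the upper unit are relayed from C4 in one event, a syn hydroboration anti to the C4 aryl group (2,3-trans-3,4-trans).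
5. Helpers: bromine at C8 of the lower unit (sends the formylation to C6 and silences ring A of the lower unit as a nucleophile) and the benzyl ethers; both leave in the last step.

Key step: step 7

Remark: flavan numbering is used (O1, C2, C3, C4, C4a, C5–C8, C8a; ring A benzo, ring C pyran, ring B the 2-aryl group); the unit bonded through C4 is the upper unit and the one bonded through C6 the lower unit; Bn = benzyl; L = the protected lower-unit residue (2R,3S)-3,5,7-tris(benzyloxy)-8-bromo-2-[3,4,5-tris(benzyloxy)phenyl]chroman-6-yl; (+)-gallocatechin, 3,4,5-tris(benzyloxy)benzoic acid and phloroglucinol are taken as purchased.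

**Route**

Step 1
Reactants: 1 (+)-gallocatechin
Product: 2 5,7,3′,4′,5′-penta-O-benzyl-(+)-gallocatechin
Conditions: BnBr (5.5 equiv), K2CO3 (6 equiv), DMF, 0 °C → rt, under argon
Reagents that add atoms: benzyl bromide, BrCc1ccccc1
Why: Williamson etherification in which K2CO3 deprotonates only the five phenols, so the secondary 3-OH stays free and no stereocentre is touched.

Step 2
Reactants: 2 5,7,3′,4′,5′-penta-O-benzyl-(+)-gallocatechin
Product: 3 3,5,7,3′,4′,5′-hexa-O-benzyl-(+)-gallocatechin
Conditions: NaH (1.5 equiv), BnBr (1.3 equiv), DMF, 0 °C → rt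
Reagents that add atoms: benzyl bromide, BrCc1ccccc1
Why: Williamson etherification of the sodium alkoxide, which shields the 3-OH from the Vilsmeier reagent and from borane in later steps.

Step 3
Reactants: 3 3,5,7,3′,4′,5′-hexa-O-benzyl-(+)-gallocatechin
Product: 4 8-bromo-3,5,7,3′,4′,5′-hexa-O-benzyl-(+)-gallocatechin
Conditions: N-bromosuccinimide (1.05 equiv), CH2Cl2, −78 °C → rt
Reagents that add atoms: N-bromosuccinimide, O=C1CCC(=O)N1Br
Why: electrophilic aromatic bromination of the phloroglucinol-type ring A, which is far more reactive than ring B and reacts at C8 (next to the ring oxygen and one OBn) in preference to C6 (between two OBn), the regiochemistry known for benzylated flavan-3-ols.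

Step 4
Reactants: 4 8-bromo-3,5,7,3′,4′,5′-hexa-O-benzyl-(+)-gallocatechin
Product: 6 8-bromo-6-formyl-3,5,7,3′,4′,5′-hexa-O-benzyl-(+)-gallocatechin (L–CHO), via iminium chloride 5 (not isolated)
Conditions: POCl3 (3 equiv), DMF, 0 → 50 °C; then H2O, rt
Reagents that add atoms: N,N-dimethylformamide, CN(C)C=O; water, O
Why: Vilsmeier–Haack formylation at C6, the only free position of ring A and ortho, ortho and para to three ether oxygens, run at a temperature at which the pyrogallol-ether ring B should not yet react.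

Step 5
Reactants: 7 3,4,5-tris(benzyloxy)benzoic acid
Product: 9 1-[3,4,5-tris(benzyloxy)phenyl]ethanone, via dilithium gem-diolate 8 (not isolated)
Conditions: MeLi (2.2 equiv), THF, 0 °C → rt; then poured into cold aq HCl
Reagents that add atoms: methyllithium, [Li]C
Why: addition of methyllithium to the lithium carboxylate stops at the gem-diolate, which collapses to the methyl ketone only on acidic quench.

Step 6
Reactants: 6 8-bromo-6-formyl-3,5,7,3′,4′,5′-hexa-O-benzyl-(+)-gallocatechin; 9 1-[3,4,5-tris(benzyloxy)phenyl]ethanone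
Product: 10 (E)-3-L-1-[3,4,5-tris(benzyloxy)phenyl]prop-2-en-1-one
Conditions: KOH (aq, 3 equiv), EtOH/THF, rt
Reagents that add atoms: none
Why: Claisen–Schmidt aldol condensation of a non-enolisable aldehyde with a methyl ketone, the E-alkene arising from E1cB dehydration under thermodynamic control.

Step 7
Reactants: 10 (E)-3-L-1-[3,4,5-tris(benzyloxy)phenyl]prop-2-en-1-one; 11 phloroglucinol
Product: 14 (4S)-4-L-2-[3,4,5-tris(benzyloxy)phenyl]-4H-chromene-5,7-diol, via ketone adduct 12 (not isolated), via cyclic hemiketal 13 (not isolated)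
Conditions: 11 (4 equiv), (R)-3,3′-bis(2,4,6-triisopropylphenyl)-1,1′-binaphthyl-2,2′-diyl N-triflylphosphoramide (10 mol %), 4 Å molecular sieves, CH2Cl2/t-BuOMe, −20 °C → rt
Reagents that add atoms: none
Why: Proposed new method: the chiral N-triflylphosphoramide protonates the enone carbonyl of 10 to a hydroxyallyl cation delocalised into the trioxygenated ring A of the lower unit, and its conjugate base, hydrogen-bonded to a hydroxyl of phloroglucinol, guides the adjacent ring carbon onto the β-carbon in a Friedel–Crafts conjugate addition (C4a–C4), after which the neighbouring phenolic oxygen adds to the ketone and the hemiketal loses water (O1–C2). The closest known reaction types are the Brønsted acid-catalysed annulation of phenols and naphthols with chalcones to 2,4-diaryl-4H-chromenes and the activation of enones by chiral N-triflylphosphoramides in Nazarov, Diels–Alder and conjugate Friedel–Crafts reactions. Ring C closes by 6-exo-trig attack of the phenol oxygen on the carbonyl carbon followed by dehydration, overall a formal [3+3] annulation of a C,O-1,3-dinucleophile with a 1,3-dielectrophile. C4 is the only new stereocentre and is controlled by the catalyst within the ion pair; the bought stereocentres of the lower unit are too remote to steer it but turn any C4 epimer into a diastereomer that can be removed by chromatography. The step needs C- over O-alkylation, single over multiple alkylation and no self-condensation: the threefold symmetry of phloroglucinol makes every ring carbon equivalent and flanked by two hydroxyls, the excess of 11 should suppress a second alkylation, and the bromine at C8 together with the substituent at C6 leaves ring A of the lower unit without a free nucleophilic position.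

Step 8
Reactants: 14 (4S)-4-L-2-[3,4,5-tris(benzyloxy)phenyl]-4H-chromene-5,7-diol
Product: 16 (2R,3S,4S)-4-L-2-[3,4,5-tris(benzyloxy)phenyl]chromane-3,5,7-triol, via C3 organoborane 15 (not isolated)
Conditions: BH3·THF (6 equiv), THF, 0 °C → rt; then 30% H2O2, aq NaOAc, 0 °C
Reagents that add atoms: borane–tetrahydrofuran, [BH3-][O+]1CCCC1 (boron of 15); hydrogen peroxide, OO (oxygen at C3)
Why: hydroboration–oxidation of a cyclic aryl enol ether, known for flav-2-enes and 1-aryl glycals, places boron at C3 and hydrogen at C2 in a syn addition on the face opposite the pseudo-axial C4 aryl group, so C2 and C3 are both set from C4 in one event (2,3-trans-3,4-trans) and the C–B bond is oxidised with retention.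

Step 9
Reactants: 16 (2R,3S,4S)-4-L-2-[3,4,5-tris(benzyloxy)phenyl]chromane-3,5,7-triol
Product: 17 target
Conditions: H2 (1 atm), Pd(OH)2/C, Et3N (1.5 equiv), THF/MeOH/H2O, rt
Reagents that add atoms: none
Why: hydrogenolysis of the nine O-benzyl ethers with concurrent hydrodebromination of C8–Br (Et3N takes up the HBr), conditions under which the benzylic C2–O1 and C4–aryl bonds of flavans are known to survive, so no stereocentre is touched.

**Compound list**

1 | (+)-gallocatechin, (2R,3S)-2-(3,4,5-trihydroxyphenyl)chromane-3,5,7-triol | O[C@H]1Cc2c(O)cc(O)cc2O[C@@H]1c1cc(O)c(O)c(O)c1 | starting material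
2 | (2R,3S)-5,7-bis(benzyloxy)-2-[3,4,5-tris(benzyloxy)phenyl]chroman-3-ol | O[C@H]1Cc2c(OCc3ccccc3)cc(OCc3ccccc3)cc2O[C@@H]1c1cc(OCc2ccccc2)c(OCc2ccccc2)c(OCc2ccccc2)c1 | intermediate
3 | (2R,3S)-3,5,7-tris(benzyloxy)-2-[3,4,5-tris(benzyloxy)phenyl]chromane | c1ccccc1CO[C@H]1Cc2c(OCc3ccccc3)cc(OCc3ccccc3)cc2O[C@@H]1c1cc(OCc2ccccc2)c(OCc2ccccc2)c(OCc2ccccc2)c1 | intermediate
4 | (2R,3S)-3,5,7-tris(benzyloxy)-8-bromo-2-[3,4,5-tris(benzyloxy)phenyl]chromane (L–H) | c1ccccc1CO[C@H]1Cc2c(OCc3ccccc3)cc(OCc3ccccc3)c(Br)c2O[C@@H]1c1cc(OCc2ccccc2)c(OCc2ccccc2)c(OCc2ccccc2)c1 | intermediate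
5 | N-(L-methylidene)-N-methylmethanaminium chloride (L–CH=NMe2+ Cl−) | c1ccccc1CO[C@H]1Cc2c(OCc3ccccc3)c(C=[N+](C)C)c(OCc3ccccc3)c(Br)c2O[C@@H]1c1cc(OCc2ccccc2)c(OCc2ccccc2)c(OCc2ccccc2)c1.[Cl-] | intermediate (not isolated)
6 | (2R,3S)-3,5,7-tris(benzyloxy)-8-bromo-2-[3,4,5-tris(benzyloxy)phenyl]chromane-6-carbaldehyde (L–CHO) | c1ccccc1CO[C@H]1Cc2c(OCc3ccccc3)c(C=O)c(OCc3ccccc3)c(Br)c2O[C@@H]1c1cc(OCc2ccccc2)c(OCc2ccccc2)c(OCc2ccccc2)c1 | intermediate
7 | 3,4,5-tris(benzyloxy)benzoic acid | OC(=O)c1cc(OCc2ccccc2)c(OCc2ccccc2)c(OCc2ccccc2)c1 | starting material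
8 | dilithium 1-[3,4,5-tris(benzyloxy)phenyl]ethane-1,1-diolate | CC([O-])([O-])c1cc(OCc2ccccc2)c(OCc2ccccc2)c(OCc2ccccc2)c1.[Li+].[Li+] | intermediate (not isolated)
9 | 1-[3,4,5-tris(benzyloxy)phenyl]ethanone | CC(=O)c1cc(OCc2ccccc2)c(OCc2ccccc2)c(OCc2ccccc2)c1 | intermediate
10 | (E)-3-L-1-[3,4,5-tris(benzyloxy)phenyl]prop-2-en-1-one | c1ccccc1CO[C@H]1Cc2c(OCc3ccccc3)c(/C=C/C(=O)c3cc(OCc4ccccc4)c(OCc4ccccc4)c(OCc4ccccc4)c3)c(OCc3ccccc3)c(Br)c2O[C@@H]1c1cc(OCc2ccccc2)c(OCc2ccccc2)c(OCc2ccccc2)c1 | intermediate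
11 | phloroglucinol (benzene-1,3,5-triol) | Oc1cc(O)cc(O)c1 | starting material
12 | (3S)-3-L-3-(2,4,6-trihydroxyphenyl)-1-[3,4,5-tris(benzyloxy)phenyl]propan-1-one | O=C(c1cc(OCc3ccccc3)c(OCc3ccccc3)c(OCc3ccccc3)c1)C[C@@H](c1c(O)cc(O)cc1O)c1c(OCc3ccccc3)c(Br)c2c(c1OCc3ccccc3)C[C@H](OCc3ccccc3)[C@@H](c3cc(OCc4ccccc4)c(OCc4ccccc4)c(OCc4ccccc4)c3)O2 | intermediate (not isolated)
13 | (4S)-4-L-2-[3,4,5-tris(benzyloxy)phenyl]chromane-2,5,7-triol (both configurations at C2) | Oc1cc(O)c2c(c1)OC(O)(c1cc(OCc3ccccc3)c(OCc3ccccc3)c(OCc3ccccc3)c1)C[C@@H]2c1c(OCc3ccccc3)c(Br)c2c(c1OCc3ccccc3)C[C@H](OCc3ccccc3)[C@@H](c3cc(OCc4ccccc4)c(OCc4ccccc4)c(OCc4ccccc4)c3)O2 | intermediate (not isolated)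
14 | (4S)-4-L-2-[3,4,5-tris(benzyloxy)phenyl]-4H-chromene-5,7-diol | Oc1cc(O)c2c(c1)OC(c1cc(OCc3ccccc3)c(OCc3ccccc3)c(OCc3ccccc3)c1)=C[C@@H]2c1c(OCc3ccccc3)c(Br)c2c(c1OCc3ccccc3)C[C@H](OCc3ccccc3)[C@@H](c3cc(OCc4ccccc4)c(OCc4ccccc4)c(OCc4ccccc4)c3)O2 | intermediate
15 | 3-boryl adduct of 14 (boron at C3 trans to the C4 aryl group and cis to the new C2–H; drawn as the monoalkylborane with free phenols, which in the flask are carried as aryloxyboranes) | Oc1cc(O)c2c(c1)O[C@H](c1cc(OCc3ccccc3)c(OCc3ccccc3)c(OCc3ccccc3)c1)[C@@H](B)[C@@H]2c1c(OCc3ccccc3)c(Br)c2c(c1OCc3ccccc3)C[C@H](OCc3ccccc3)[C@@H](c3cc(OCc4ccccc4)c(OCc4ccccc4)c(OCc4ccccc4)c3)O2 | intermediate (not isolated)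
16 | (2R,3S,4S)-4-L-2-[3,4,5-tris(benzyloxy)phenyl]chromane-3,5,7-triol | Oc1cc(O)c2c(c1)O[C@H](c1cc(OCc3ccccc3)c(OCc3ccccc3)c(OCc3ccccc3)c1)[C@@H](O)[C@@H]2c1c(OCc3ccccc3)c(Br)c2c(c1OCc3ccccc3)C[C@H](OCc3ccccc3)[C@@H](c3cc(OCc4ccccc4)c(OCc4ccccc4)c(OCc4ccccc4)c3)O2 | intermediate
17 | (2R,3S,4R)-4-[(2R,3S)-3,5,7-trihydroxy-2-(3,4,5-trihydroxyphenyl)chroman-6-yl]-2-(3,4,5-trihydroxyphenyl)chromane-3,5,7-triol | Oc1cc(O)c2c(c1)O[C@H](c1cc(O)c(O)c(O)c1)[C@@H](O)[C@@H]2c1c(O)cc2c(c1O)C[C@H](O)[C@@H](c1cc(O)c(O)c(O)c1)O2 | target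

**Step count and risks**

Total: 9 steps. Longest linear sequence: 8 steps (steps 1–4 and 6–9, from (+)-gallocatechin).

Steps most likely to fail:

1. Step 7 (proposed new method). The facial discrimination in the ion pair may be weak or opposite in sense, the cascade may stall at the open-chain ketone or the hemiketal, the conjugate addition may revert on warming and erode the C4 configuration, or the 4H-chromene may lose hydride from C4 to protonated enone. The fallback uses the known cationic interflavan coupling; it sets out from 3 and 4 and comes back to the route at 17. Compound 3 is oxidised at C4 with 2,3-dichloro-5,6-dicyano-1,4-benzoquinone in CH2Cl2 in the presence of 2-ethoxyethanol to the 4-(2-ethoxyethoxy) ether F1. Me3SiOTf in CH2Cl2 at −78 °C ionises F1 to the flavan-4-yl cation, which an excess of 4, with C8 blocked, can take up only at C6; after separation from the 3,4-cis isomer this should give the fully benzylated 4α→6 dimer F2. F2 is hydrogenolysed under the conditions of step 9 to 17. Here the C4–C6 bond is formed last and the upper unit also comes from (+)-gallocatechin.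

2. Step 4. The hindered, bromine-deactivated C6 may react sluggishly, ipso attack may displace or move the bromine, and ring B may be formylated in competition. The fallback sets out from 4 and comes back at 6. Compound 4 is iodinated at C6 with N-iodosuccinimide and catalytic CF3CO2H in CH2Cl2 to the 8-bromo-6-iodo compound F3. iPrMgCl·LiCl in THF at −40 °C exchanges the C–I bond in preference to the C–Br bond, and the arylmagnesium species is quenched with DMF to give 6.

3. Step 8. The 3-boryl intermediate may undergo β-elimination with the ring oxygen as leaving group and open ring C, the free phenols consume borane, and the facial selectivity may be incomplete. The fallback sets out from 14 and comes back at 16. Compound 14 is dihydroxylated on the face opposite the C4 aryl group with catalytic OsO4 and N-methylmorpholine N-oxide in acetone/water to the 2,3-dihydroxy hemiketal F4. Et3SiH and BF3·OEt2 in CH2Cl2/MeCN at −40 °C then reduce the anomeric hydroxyl through the C2 oxocarbenium ion, with axial hydride delivery as in C-aryl glycoside synthesis, which places the 2-aryl group equatorial and trans to the 3-OH and gives 16.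

**Further compounds**

F1 | step 7 | (2R,3S)-3,5,7-tris(benzyloxy)-4β-(2-ethoxyethoxy)-2-[3,4,5-tris(benzyloxy)phenyl]chromane (3,4-cis; the C4 configuration is lost on ionisation) | c1ccccc1COc1cc(OCc3ccccc3)c2c(c1)O[C@H](c1cc(OCc3ccccc3)c(OCc3ccccc3)c(OCc3ccccc3)c1)[C@@H](OCc1ccccc1)[C@H]2OCCOCC
F2 | step 7 | 3,5,7-tris(benzyloxy)-4α-L-2-[3,4,5-tris(benzyloxy)phenyl]chromane with 2R,3S and 3,4-trans | c1ccccc1COc1cc(OCc3ccccc3)c2c(c1)O[C@H](c1cc(OCc3ccccc3)c(OCc3ccccc3)c(OCc3ccccc3)c1)[C@@H](OCc1ccccc1)[C@@H]2c1c(OCc3ccccc3)c(Br)c2c(c1OCc3ccccc3)C[C@H](OCc3ccccc3)[C@@H](c3cc(OCc4ccccc4)c(OCc4ccccc4)c(OCc4ccccc4)c3)O2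
F3 | step 4 | (2R,3S)-3,5,7-tris(benzyloxy)-8-bromo-6-iodo-2-[3,4,5-tris(benzyloxy)phenyl]chromane | c1ccccc1CO[C@H]1Cc2c(OCc3ccccc3)c(I)c(OCc3ccccc3)c(Br)c2O[C@@H]1c1cc(OCc2ccccc2)c(OCc2ccccc2)c(OCc2ccccc2)c1
F4 | step 8 | (3S,4S)-4-L-2-[3,4,5-tris(benzyloxy)phenyl]chromane-2,3,5,7-tetrol (3-OH trans to the C4 aryl group; both configurations at C2) | Oc1cc(O)c2c(c1)OC(O)(c1cc(OCc3ccccc3)c(OCc3ccccc3)c(OCc3ccccc3)c1)[C@@H](O)[C@@H]2c1c(OCc3ccccc3)c(Br)c2c(c1OCc3ccccc3)C[C@H](OCc3ccccc3)[C@@H](c3cc(OCc4ccccc4)c(OCc4ccccc4)c(OCc4ccccc4)c3)O2
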